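## Retrosynthetic overview

1. Target ⇒ its 5,7-bis-MOM ether ⇒ 5,7-bis(methoxymethoxy)-6-(1-methylpiperidin-2-yl)chromone + (4-hydroxyphenyl)boronic acid; an enantioselective rhodium-catalysed 1,4-addition sets C2 and attaches ring B last.
2. Chromone ⇒ o-hydroxyacetophenone (enaminone annulation closes ring C) ⇒ phenol (ortho C-acetylation) ⇒ 2-arylpiperidine (para C–H borylation/oxidation puts in the third ring A oxygen as the only free OH, so ring C can close only to the 6-substituted isomer).
3. (R)-2-Aryl-1-methylpiperidine ⇒ N-benzyl-N-methylpyrrolidinium salt by an enantioselective [1,2]-Stevens ring expansion (five- to six-membered ring; sets the piperidine centre; new step).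
4. Ammonium salt ⇒ 1-methylpyrrolidine + 2,6-bis(methoxymethoxy)benzyl chloride ⇒ ortho-lithiation/hydroxymethylation of bis-MOM resorcinol.
5. Ring order: ring A (resorcinol, bought) → pyrrolidinium → piperidine → pyranone ring C → ring B.

Assumption: the sense of asymmetric induction in step 9 is taken as written; if a first run shows the opposite sense, the antipodal ligand (the (R)-bisphosphine) is used with no other change. In step 4, the sparteine enantiomer that leads to the drawn configuration is assigned by a first run.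

## Route

Step 1
Reactants: 1 resorcinol
Product: 2 1,3-bis(methoxymethoxy)benzene
Conditions: NaH (2.4 equiv), MOMCl (2.4 equiv), DMF, 0 °C → rt
Reagents that add atoms: chloromethyl methyl ether (MOMCl) COCCl
Why: Williamson-type O-alkylation of the bis-phenoxide gives the bis-acetal, whose MOM groups direct the next lithiation and survive every basic step.

Step 2
Reactants: 2 1,3-bis(methoxymethoxy)benzene; 3 formaldehyde (used as dry paraformaldehyde)
Product: 5 [2,6-bis(methoxymethoxy)phenyl]methanol, via aryllithium 4 (not isolated)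
Conditions: n-BuLi (1.1 equiv), THF, 0 °C, 1 h; (CH2O)n, −78 °C → rt; H2O
Reagents that add atoms: none
Why: Directed ortho-metalation removes the C2–H flanked by both MOM ethers, and the aryllithium adds to formaldehyde (hydroxymethylation).

Step 3
Reactants: 5 [2,6-bis(methoxymethoxy)phenyl]methanol; 6 1-methylpyrrolidine
Product: 8 1-[[2,6-bis(methoxymethoxy)phenyl]methyl]-1-methylpyrrolidin-1-ium chloride, via benzyl chloride 7 (not isolated)
Conditions: MsCl (1.2 equiv), Et3N (1.5 equiv), CH2Cl2, 0 °C; cold aqueous wash; then 6 (2 equiv), MeCN, rt → 40 °C; crystallise from MeCN/Et2O, dry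
Reagents that add atoms: methanesulfonyl chloride CS(=O)(=O)Cl
Why: The electron-rich benzylic mesylate collapses to the chloride in situ, and Menshutkin quaternisation of the unhindered tertiary amine gives a crystalline salt.

Step 4
Reactants: 8 1-[[2,6-bis(methoxymethoxy)phenyl]methyl]-1-methylpyrrolidin-1-ium chloride
Product: 10 (2R)-2-[2,6-bis(methoxymethoxy)phenyl]-1-methylpiperidine, via ammonium ylide 9 (not isolated)
Conditions: s-BuLi (1.15 equiv), sparteine (1.3 equiv, the enantiomer that gives the (2R)-piperidine), toluene–TBME, −78 °C, 2 h; then −78 → −10 °C; H2O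
Reagents that add atoms: none
Why: Proposed new method: sparteine-ligated s-BuLi removes one of the two enantiotopic benzylic protons (acidified by N+ and held by Li–O chelation to an ortho MOM oxygen) to give a configurationally defined α-ammonio benzyllithium (ylide 9); on warming, a ring N–CH2 bond migrates to this carbon in a [1,2]-Stevens shift through a tethered, caged radical pair that recombines faster than it rotates, so the C–Li configuration is carried into C2 while the pyrrolidinium becomes a piperidine; irreversible kinetic deprotonation keeps the ylide at the benzylic carbon, and the [2,3] Sommelet–Hauser path has no free ortho position; the closest known reaction types are the base-mediated Stevens ring expansion of N-benzylazetidinium salts to 2-arylpyrrolidines, N-to-C chirality transfer in Stevens shifts, and sparteine- or bis(oxazoline)-controlled asymmetric benzylic lithiation and [1,2]-Wittig rearrangement.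

Step 5
Reactants: 10 (2R)-2-[2,6-bis(methoxymethoxy)phenyl]-1-methylpiperidine
Product: 12 3,5-bis(methoxymethoxy)-4-[(2R)-1-methylpiperidin-2-yl]phenol, via aryl boronate 11 (not isolated)
Conditions: [Ir(OMe)(cod)]2 (1.5 mol %), 4,4'-di-tert-butyl-2,2'-bipyridine (3 mol %), bis(pinacolato)diboron (1.0 equiv), THF, 65 °C; then aq. NaOH, 30 % H2O2, 0 °C, 30 min
Reagents that add atoms: hydrogen peroxide OO
Why: Sterically controlled iridium-catalysed arene C–H borylation takes the only C–H with no ortho substituent (para to the piperidine), and brief cold basic peroxide oxidation turns C–B into C–OH without touching the stereocentre or, in that time, the hindered amine.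

Step 6
Reactants: 12 3,5-bis(methoxymethoxy)-4-[(2R)-1-methylpiperidin-2-yl]phenol; 13 acetyl chloride
Product: 15 1-[6-hydroxy-2,4-bis(methoxymethoxy)-3-[(2R)-1-methylpiperidin-2-yl]phenyl]ethan-1-one, via magnesium phenolate 14 (not isolated)
Conditions: EtMgBr (1.05 equiv), Et2O–toluene, 0 °C; AcCl (1.1 equiv), toluene, 0 °C → rt; aq. NH4Cl
Reagents that add atoms: none
Why: Ortho-selective C-acylation of a bromomagnesium phenolate (chelation-delivered Friedel–Crafts acylation in a non-coordinating solvent) acetylates one of the two equivalent positions next to the free OH without acid, so both MOM ethers stay on.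

Step 7
Reactants: 15 1-[6-hydroxy-2,4-bis(methoxymethoxy)-3-[(2R)-1-methylpiperidin-2-yl]phenyl]ethan-1-one; 16 N,N-dimethylformamide dimethyl acetal
Product: 18 5,7-bis(methoxymethoxy)-6-[(2R)-1-methylpiperidin-2-yl]-4H-chromen-4-one, via enaminone 17 (not isolated)
Conditions: 16 (3 equiv), toluene, 100 °C; then AcOH, CH2Cl2, 40 °C
Reagents that add atoms: none
Why: Condensation of the methyl ketone with the amide acetal gives the enaminone, and addition–elimination by the only free phenol closes the pyranone (enaminone chromone synthesis), which fixes the 6-substitution pattern because the two oxygens flanking the piperidine are still MOM ethers.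

Step 8
Reactants: 19 4-bromophenol
Product: 21 (4-hydroxyphenyl)boronic acid, via dilithio phenolate 20 (not isolated)
Conditions: n-BuLi (2.2 equiv), THF, −78 → 0 °C; B(OiPr)3, −78 °C → rt; 1 M HCl
Reagents that add atoms: triisopropyl borate CC(C)OB(OC(C)C)OC(C)C; water O
Why: Deprotonation of the phenol followed by bromine–lithium exchange gives the dilithio species, which is trapped by the borate and hydrolysed (lithiation–borylation).

Step 9
Reactants: 18 5,7-bis(methoxymethoxy)-6-[(2R)-1-methylpiperidin-2-yl]-4H-chromen-4-one; 21 (4-hydroxyphenyl)boronic acid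
Product: 23 (2S)-5,7-dihydroxy-2-(4-hydroxyphenyl)-6-[(2R)-1-methylpiperidin-2-yl]-2,3-dihydro-4H-chromen-4-one (target), via flavanone 22 (not isolated)
Conditions: [Rh(OH)(cod)]2 (1.5 mol %), (S)-MeO-F12-BIPHEP [(S)-6,6'-dimethoxy-2,2'-bis[bis(3,4,5-trifluorophenyl)phosphino]-1,1'-biphenyl] (3.3 mol %), 21 (3 equiv), toluene–H2O (10:1), 30 °C; then concentrate, 3 M HCl in MeOH, 40 °C; NaHCO3 to pH 7
Reagents that add atoms: none
Why: Rhodium-catalysed asymmetric 1,4-addition of the arylboronic acid to the chromone (Hayashi–Miyaura reaction) with an electron-poor atropisomeric bisphosphine delivers the aryl group to one face of C2 under ligand control, giving (2S) independently of the remote piperidine centre under base-free conditions that do not open the flavanone, and acid-catalysed acetal exchange in methanol then removes both MOM groups without touching C2 (the product is kept at pH 7 or below).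

## Compound list

1 | resorcinol | Oc1cccc(O)c1 | starting material
2 | 1,3-bis(methoxymethoxy)benzene | COCOc1cccc(OCOC)c1 | intermediate
3 | formaldehyde (as paraformaldehyde) | C=O | starting material
4 | [2,6-bis(methoxymethoxy)phenyl]lithium | [Li]c1c(OCOC)cccc1OCOC | intermediate (not isolated)
5 | [2,6-bis(methoxymethoxy)phenyl]methanol | OCc1c(OCOC)cccc1OCOC | intermediate
6 | 1-methylpyrrolidine | CN1CCCC1 | starting material
7 | 2-(chloromethyl)-1,3-bis(methoxymethoxy)benzene | ClCc1c(OCOC)cccc1OCOC | intermediate (not isolated)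
8 | 1-[[2,6-bis(methoxymethoxy)phenyl]methyl]-1-methylpyrrolidin-1-ium chloride | C[N+]1(Cc2c(OCOC)cccc2OCOC)CCCC1.[Cl-] | intermediate
9 | benzylic ammonium ylide of 8 (lithium–sparteine bound) | C[N+]1([CH-]c2c(OCOC)cccc2OCOC)CCCC1 | intermediate (not isolated)
10 | (2R)-2-[2,6-bis(methoxymethoxy)phenyl]-1-methylpiperidine | CN1CCCC[C@@H]1c1c(OCOC)cccc1OCOC | intermediate
11 | (2R)-2-[2,6-bis(methoxymethoxy)-4-(4,4,5,5-tetramethyl-1,3,2-dioxaborolan-2-yl)phenyl]-1-methylpiperidine | CN1CCCC[C@@H]1c1c(OCOC)cc(B2OC(C)(C)C(C)(C)O2)cc1OCOC | intermediate (not isolated)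
12 | 3,5-bis(methoxymethoxy)-4-[(2R)-1-methylpiperidin-2-yl]phenol | CN1CCCC[C@@H]1c1c(OCOC)cc(O)cc1OCOC | intermediate
13 | acetyl chloride | CC(Cl)=O | starting material
14 | bromomagnesium 3,5-bis(methoxymethoxy)-4-[(2R)-1-methylpiperidin-2-yl]phenolate | CN1CCCC[C@@H]1c1c(OCOC)cc(O[Mg]Br)cc1OCOC | intermediate (not isolated)
15 | 1-[6-hydroxy-2,4-bis(methoxymethoxy)-3-[(2R)-1-methylpiperidin-2-yl]phenyl]ethan-1-one | CN1CCCC[C@@H]1c1c(OCOC)cc(O)c(C(C)=O)c1OCOC | intermediate
16 | N,N-dimethylformamide dimethyl acetal | COC(OC)N(C)C | starting material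
17 | (2E)-3-(dimethylamino)-1-[6-hydroxy-2,4-bis(methoxymethoxy)-3-[(2R)-1-methylpiperidin-2-yl]phenyl]prop-2-en-1-one | CN1CCCC[C@@H]1c1c(OCOC)cc(O)c(C(=O)/C=C/N(C)C)c1OCOC | intermediate (not isolated)
18 | 5,7-bis(methoxymethoxy)-6-[(2R)-1-methylpiperidin-2-yl]-4H-chromen-4-one | CN1CCCC[C@@H]1c1c(OCOC)cc2OC=CC(=O)c2c1OCOC | intermediate
19 | 4-bromophenol | Oc1ccc(Br)cc1 | starting material
20 | lithium 4-lithiophenolate | [Li]Oc1ccc([Li])cc1 | intermediate (not isolated)
21 | (4-hydroxyphenyl)boronic acid | OB(O)c1ccc(O)cc1 | intermediate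
22 | (2S)-2-(4-hydroxyphenyl)-5,7-bis(methoxymethoxy)-6-[(2R)-1-methylpiperidin-2-yl]-2,3-dihydro-4H-chromen-4-one | CN1CCCC[C@@H]1c1c(OCOC)cc2c(c1OCOC)C(=O)C[C@@H](c1ccc(O)cc1)O2 | intermediate (not isolated)
23 | (2S)-5,7-dihydroxy-2-(4-hydroxyphenyl)-6-[(2R)-1-methylpiperidin-2-yl]-2,3-dihydro-4H-chromen-4-one | CN1CCCC[C@@H]1c1c(O)cc2c(c1O)C(=O)C[C@@H](c1ccc(O)cc1)O2 | target

## Step count and risks

Total steps: 9. Longest linear sequence: 8 (steps 1–7 and 9); step 8 is a one-step side branch.

**Step 4 (proposed new step).** The risks are an unknown level of enantioselectivity, ring opening of the ylide by α',β-elimination to an N-but-3-enyl amine, methyl instead of ring-carbon migration, and poor solubility of the salt. The fallback uses known sulfinimine chemistry, sets out from aryllithium 4 and comes back at 10. Compound 4 is transmetalated with MgBr2·OEt2 to [2,6-bis(methoxymethoxy)phenyl]magnesium bromide F1. F1 is added at −48 °C in toluene–CH2Cl2 to (R,E)-N-(5-chloropentylidene)-2-methylpropane-2-sulfinamide F2, itself made from 5-chloropentanal and (R)-2-methylpropane-2-sulfinamide with CuSO4 in CH2Cl2. The chelation-controlled addition gives (R)-N-[(1R)-1-[2,6-bis(methoxymethoxy)phenyl]-5-chloropentyl]-2-methylpropane-2-sulfinamide F3. KN(SiMe3)2 in THF closes the ring to (2R)-2-[2,6-bis(methoxymethoxy)phenyl]-1-[(R)-tert-butylsulfinyl]piperidine F4. HCl (2 equiv) in MeOH at 0 °C removes the auxiliary to give (2R)-2-[2,6-bis(methoxymethoxy)phenyl]piperidine F5, and reductive methylation with aqueous formaldehyde 3 and NaBH(OAc)3 gives 10.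

**Step 6.** The phenolate may be O-acetylated instead of C-acetylated, and the tertiary amine may turn acetyl chloride into ketene. The fallback sets out from 12 and comes back at 15, building the acetyl group one carbon at a time. Ortho-formylation of 12 with MgCl2, Et3N and paraformaldehyde 3 in MeCN at reflux gives 6-hydroxy-2,4-bis(methoxymethoxy)-3-[(2R)-1-methylpiperidin-2-yl]benzaldehyde F6. MeMgBr (3 equiv, THF, 0 °C) gives 2-(1-hydroxyethyl)-3,5-bis(methoxymethoxy)-4-[(2R)-1-methylpiperidin-2-yl]phenol F7 as both carbinol epimers, and MnO2 in CH2Cl2 oxidises the benzylic alcohol to 15.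

**Step 9.** The electron-rich, 5,6-disubstituted chromone may add slowly, the amine may bind rhodium, the electron-rich boronic acid may protodeboronate, and the facial selectivity is assigned by analogy. The fallback sets out from 15 and 19 and comes back at 22, replacing catalyst control by separation of diastereomers. Compound 19 is treated with n-BuLi (2.2 equiv) and then DMF to give 4-hydroxybenzaldehyde F8. Claisen–Schmidt condensation of 15 with F8 (KOH, EtOH, rt) gives (2E)-1-[6-hydroxy-2,4-bis(methoxymethoxy)-3-[(2R)-1-methylpiperidin-2-yl]phenyl]-3-(4-hydroxyphenyl)prop-2-en-1-one F9. NaOAc in EtOH at reflux closes the ring by oxa-Michael addition to 22 and its epimer (2R)-2-(4-hydroxyphenyl)-5,7-bis(methoxymethoxy)-6-[(2R)-1-methylpiperidin-2-yl]-2,3-dihydro-4H-chromen-4-one F10. The two are diastereomers because the piperidine centre is fixed, so they are separated by preparative HPLC, and F10 is re-equilibrated through F9 with NaOAc. Isolated 22 is then deprotected with HCl in MeOH as in the second stage of step 9.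

Further compounds
F1 | step 4 | [2,6-bis(methoxymethoxy)phenyl]magnesium bromide | Br[Mg]c1c(OCOC)cccc1OCOC
F2 | step 4 | (R,E)-N-(5-chloropentylidene)-2-methylpropane-2-sulfinamide | CC(C)(C)[S@@](=O)/N=C/CCCCCl
F3 | step 4 | (R)-N-[(1R)-1-[2,6-bis(methoxymethoxy)phenyl]-5-chloropentyl]-2-methylpropane-2-sulfinamide | CC(C)(C)[S@@](=O)N[C@H](CCCCCl)c1c(OCOC)cccc1OCOC
F4 | step 4 | (2R)-2-[2,6-bis(methoxymethoxy)phenyl]-1-[(R)-tert-butylsulfinyl]piperidine | CC(C)(C)[S@@](=O)N1CCCC[C@@H]1c1c(OCOC)cccc1OCOC
F5 | step 4 | (2R)-2-[2,6-bis(methoxymethoxy)phenyl]piperidine | N1CCCC[C@@H]1c1c(OCOC)cccc1OCOC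
F6 | step 6 | 6-hydroxy-2,4-bis(methoxymethoxy)-3-[(2R)-1-methylpiperidin-2-yl]benzaldehyde | CN1CCCC[C@@H]1c1c(OCOC)cc(O)c(C=O)c1OCOC
F7 | step 6 | 2-(1-hydroxyethyl)-3,5-bis(methoxymethoxy)-4-[(2R)-1-methylpiperidin-2-yl]phenol (both carbinol epimers) | CN1CCCC[C@@H]1c1c(OCOC)cc(O)c(C(C)O)c1OCOC
F8 | step 9 | 4-hydroxybenzaldehyde | O=Cc1ccc(O)cc1
F9 | step 9 | (2E)-1-[6-hydroxy-2,4-bis(methoxymethoxy)-3-[(2R)-1-methylpiperidin-2-yl]phenyl]-3-(4-hydroxyphenyl)prop-2-en-1-one | CN1CCCC[C@@H]1c1c(OCOC)cc(O)c(C(=O)/C=C/c2ccc(O)cc2)c1OCOC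
F10 | step 9 | (2R)-2-(4-hydroxyphenyl)-5,7-bis(methoxymethoxy)-6-[(2R)-1-methylpiperidin-2-yl]-2,3-dihydro-4H-chromen-4-one | CN1CCCC[C@@H]1c1c(OCOC)cc2c(c1OCOC)C(=O)C[C@H](c1ccc(O)cc1)O2
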